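## Retrosynthetic overview

1. The strategy rests on the E-trisubstituted C11=C12 alkene next to the C10 carbinol in the 14-membered carbocycle (C1–C14). It is carried as the ring alkyne C11≡C12, so the carbocycle is opened at C11≡C12 to a diyne with methyl caps on C11 and C12 (ring-closing alkyne metathesis). The alkene is written afterwards by C10–OH-directed trans-hydrosilylation (Si on C12), iododesilylation and Negishi methylation, then acetylation.
2. Diyne: C4–C5 by B-alkyl Suzuki–Miyaura coupling of Z-vinyl iodide 14 (fragment A: C1–C4, C12–C15) with the 9-BBN adduct of Z-dienol 17 (fragment B: C5–C10, Z-C7=C8 taken from the pyranone ring). C10–C11 by propynyl Grignard addition, oxidation and Noyori reduction (sets C10).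
3. C8 and C7 from C10 by iodocarbonate cyclisation and epoxide closure. C1 by Evans alkylation of the hept-5-ynoyl imide with (2Z)-1-bromo-3-iodobut-2-ene. C15 carbinol by MeMgBr.
4. Ring order: oxirane (C7–C8–O) on the open chain in step 17, then the 14-membered carbocycle in step 19.

Key step: step 19

Remark: cembrane numbering is used for all intermediates (C1 bears C15; methyl groups on C4, C8, C12; ring carbons C1–C14). 1-Propynylmagnesium bromide is used as its commercial THF solution in place of propyne gas.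

## Route

Step 1
Reactants: 1 but-2-yn-1-ol
Product: 3 (2Z)-3-iodobut-2-en-1-ol, via cyclic alkenylalanate 2 (not isolated)
Conditions: NaAlH2(OCH2CH2OMe)2 (1.5 equiv), THF, 0 °C to rt; then I2, THF, −78 to 0 °C
Reagents that add atoms: iodine, II
Why: Hydroxyl-directed trans-hydroalumination of the propargylic alcohol puts aluminium on C3 inside a five-membered alkoxyalanate, and iodinolysis with retention gives the Z-iodoalkene with iodine cis to CH2OH.

Step 2
Reactants: 3 (2Z)-3-iodobut-2-en-1-ol
Product: 4 (2Z)-1-bromo-3-iodobut-2-ene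
Conditions: CBr4, PPh3, CH2Cl2, 0 °C
Reagents that add atoms: carbon tetrabromide, BrC(Br)(Br)Br
Why: Appel bromination converts the primary allylic alcohol into the bromide without touching the vinyl iodide or the alkene geometry.

Step 3
Reactants: 5 hept-5-ynoic acid; 6 (4S)-4-benzyl-1,3-oxazolidin-2-one
Product: 8 (4S)-4-benzyl-3-(hept-5-ynoyl)-1,3-oxazolidin-2-one, via mixed pivalic anhydride 7 (not isolated)
Conditions: t-BuCOCl, Et3N, THF, −20 °C; then 6, LiCl, rt
Reagents that add atoms: none
Why: N-acylation of the oxazolidinone through the mixed pivalic anhydride with LiCl/Et3N activation is the standard entry to Evans imides.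

Step 4
Reactants: 8 (4S)-4-benzyl-3-(hept-5-ynoyl)-1,3-oxazolidin-2-one; 4 (2Z)-1-bromo-3-iodobut-2-ene
Product: 10 (4S)-4-benzyl-3-[(2R)-2-[(2Z)-3-iodobut-2-en-1-yl]hept-5-ynoyl]-1,3-oxazolidin-2-one, via sodium Z-enolate 9 (not isolated)
Conditions: NaN(SiMe3)2, THF, −78 °C; then 4, −78 to −45 °C
Reagents that add atoms: none
Why: Evans alkylation, in which the chelated sodium Z-enolate is attacked by the allylic bromide on the face opposite the benzyl group, sets C1 as R.

Step 5
Reactants: 10 alkylated imide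
Product: 11 methyl (2R)-2-[(2Z)-3-iodobut-2-en-1-yl]hept-5-ynoate
Conditions: MeMgBr added to MeOH (gives MeOMgBr); then 10, CH2Cl2/MeOH, 0 °C
Reagents that add atoms: methanol, CO
Why: Bromomagnesium methoxide transesterifies the imide at the exocyclic carbonyl (auxiliary removal by alcoholysis) without epimerising C1.

Step 6
Reactants: 11 methyl ester
Product: 13 (3R)-3-[(2Z)-3-iodobut-2-en-1-yl]-2-methyloct-6-yn-2-ol, via methyl ketone 12 (not isolated)
Conditions: MeMgBr (4 equiv), THF, 0 °C to rt; aq. NH4Cl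
Reagents that add atoms: methylmagnesium bromide, C[Mg]Br
Why: Double Grignard addition to the ester gives the C15 dimethylcarbinol, addition to the intermediate ketone being faster than enolisation so that C1 is kept, and the vinyl iodide is inert to MeMgBr at this temperature.

Step 7
Reactants: 13 tertiary alcohol
Product: 14 triethylsilyl ether of 13 (fragment A)
Conditions: Et3SiOTf, 2,6-lutidine, CH2Cl2, −78 to 0 °C
Reagents that add atoms: triethylsilyl trifluoromethanesulfonate, CC[Si](CC)(CC)OS(=O)(=O)C(F)(F)F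
Why: Silylation of the hindered tertiary alcohol with the silyl triflate protects C15–OH for the organometallic, halogen and alkylidyne chemistry ahead.

Step 8
Reactants: 15 4-methyl-5,6-dihydro-2H-pyran-2-one
Product: 16 4-methyl-5,6-dihydro-2H-pyran-2-ol (lactol, anomers)
Conditions: i-Bu2AlH (1.05 equiv), CH2Cl2, −78 °C; aq. potassium sodium tartrate
Reagents that add atoms: none
Why: Partial reduction of the unsaturated δ-lactone with one equivalent of i-Bu2AlH at −78 °C should stop at the aluminium hemiacetal, which gives the lactol on work-up (lactone-to-lactol reduction).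

Step 9
Reactants: 16 lactol
Product: 17 (3Z)-3-methylhexa-3,5-dien-1-ol (fragment B)
Conditions: Ph3PCH3Br, KOt-Bu, THF, 0 °C; then 16, 0 °C to rt
Reagents that add atoms: methyltriphenylphosphonium bromide, [Br-].C[P+](c1ccccc1)(c1ccccc1)c1ccccc1
Why: Wittig methylenation of the ring-opened hydroxy enal form of the lactol gives the diene, and the Z geometry of C7=C8 is inherited from the ring.

Step 10
Reactants: 17 (3Z)-3-methylhexa-3,5-dien-1-ol; 14 fragment A vinyl iodide
Product: 19 (3Z,7Z,10R)-3,7-dimethyl-10-[2-(triethylsilyloxy)propan-2-yl]pentadeca-3,7-dien-13-yn-1-ol, via bis-borylated alkene 18 (not isolated)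
Conditions: 17, 9-BBN (2.3 equiv), THF, 0 °C to rt; then aq. Cs2CO3, 14, Pd(dppf)Cl2 (5 mol%), AsPh3, DMF, rt
Reagents that add atoms: none
Why: Hydroboration with 9-BBN puts boron on the terminal carbon C5 of the diene (the hydroxyl is carried as its borinate; the trisubstituted alkene is not touched), and B-alkyl Suzuki–Miyaura coupling forms C4–C5 with retention at the vinyl iodide, giving Z-C3=C4.

Step 11
Reactants: 19 primary alcohol
Product: 20 (3Z,7Z,10R)-3,7-dimethyl-10-[2-(triethylsilyloxy)propan-2-yl]pentadeca-3,7-dien-13-ynal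
Conditions: Dess–Martin periodinane, NaHCO3, CH2Cl2, 0 °C; used crude
Reagents that add atoms: none
Why: Dess–Martin oxidation under bicarbonate buffer should give the β,γ-unsaturated aldehyde without migration of the C7=C8 alkene into conjugation.

Step 12
Reactants: 20 aldehyde
Product: 21 (4RS,6Z,10Z,13R)-6,10-dimethyl-13-[2-(triethylsilyloxy)propan-2-yl]octadeca-6,10-dien-2,16-diyn-4-ol (C10 epimers)
Conditions: CH3C≡CMgBr (0.5 M in THF), THF, −78 °C
Reagents that add atoms: 1-propynylmagnesium bromide, CC#C[Mg]Br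
Why: Grignard addition of the propynyl nucleophile forms C10–C11, and the uncontrolled C10 configuration is corrected by the oxidation and reduction that follow.

Step 13
Reactants: 21 propargylic alcohol (C10 epimers)
Product: 22 (6Z,10Z,13R)-6,10-dimethyl-13-[2-(triethylsilyloxy)propan-2-yl]octadeca-6,10-dien-2,16-diyn-4-one
Conditions: Dess–Martin periodinane, NaHCO3, CH2Cl2, 0 °C
Reagents that add atoms: none
Why: Dess–Martin oxidation of the propargylic alcohol gives the ynone under neutral buffered conditions that should leave the skipped C7=C8 alkene in place.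

Step 14
Reactants: 22 ynone
Product: 23 (4S,6Z,10Z,13R)-6,10-dimethyl-13-[2-(triethylsilyloxy)propan-2-yl]octadeca-6,10-dien-2,16-diyn-4-ol
Conditions: Ru[(S,S)-TsDPEN](p-cymene) (3 mol%, base-free), i-PrOH, rt
Reagents that add atoms: none
Why: Noyori asymmetric transfer hydrogenation of the ynone sets C10 as S, the (S,S)-ligand telling the alkynyl flank from the alkyl flank in the six-membered hydride/proton transfer.

Step 15
Reactants: 23 (S)-propargylic alcohol
Product: 24 tert-butyl carbonate of 23 (C10–OCO2t-Bu)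
Conditions: Boc2O, DMAP (0.2 equiv), MeCN, rt
Reagents that add atoms: di-tert-butyl dicarbonate, CC(C)(C)OC(=O)OC(=O)OC(C)(C)C
Why: DMAP-catalysed acylation of the secondary alcohol installs the carbonate that will deliver oxygen to C8.

Step 16
Reactants: 24 tert-butyl carbonate
Product: 25 cyclic iodocarbonate (1,3-dioxan-2-one through O–C10 and O–C8, iodine on C7; 1R,7R,8R,10S)
Conditions: IBr (1.05 equiv), toluene, −85 °C; aq. Na2S2O3/NaHCO3
Reagents that add atoms: iodine monobromide, IBr
Why: Iodocarbonate cyclisation (halocyclisation of a homoallylic tert-butyl carbonate), in which the iodonium on C7=C8 is captured 6-exo by the carbonate carbonyl at the more substituted C8 through a chair with the C10 propynyl group equatorial, sets C8 syn to C10–O and C7 by anti addition, and loss of the tert-butyl group makes it irreversible.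

Step 17
Reactants: 25 cyclic iodocarbonate
Product: 27 epoxy alcohol (C10–OH free, C15–OSiEt3; 1R,3Z,7S,8R,10S), via iodo diol 26 (not isolated)
Conditions: K2CO3, MeOH, rt
Reagents that add atoms: none
Why: Methanolysis of the cyclic carbonate frees the C8 alkoxide, which displaces iodide at C7 with inversion (Williamson-type epoxide closure), so the anti iodo-oxygen pair from the Z alkene becomes the cis-epoxide (7S,8R).

Step 18
Reactants: 27 epoxy alcohol
Product: 28 acyclic epoxy diyne bis(triethylsilyl) ether (1R,3Z,7S,8R,10S; methyl-capped alkynes at C11 and C12)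
Conditions: Et3SiCl, imidazole, DMAP (cat.), CH2Cl2, 0 °C to rt
Reagents that add atoms: chlorotriethylsilane, CC[Si](Cl)(CC)CC
Why: Silylation of the secondary propargylic alcohol under imidazole conditions, which are not Lewis acidic and so spare the epoxide, gives the metathesis substrate.

Step 19
Reactants: 28 acyclic epoxy diyne bis(triethylsilyl) ether
Product: 29 (1R,3Z,7S,8R,10S)-7,8-epoxy-10,15-bis(triethylsilyloxy)-20-norcembr-3-en-11-yne (14-membered cycloalkyne)
Conditions: [Mo(≡CC6H4OMe-4)(OSiPh3)3] (15 mol%), 5 Å molecular sieves, toluene (2 mM), rt to 80 °C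
Reagents that add atoms: none
Why: The molybdenum alkylidyne adds to one methyl-capped alkyne by [2+2] cycloaddition to a metallacyclobutadiene, cycloreversion releases but-2-yne (taken up by the 5 Å sieves, which drives the equilibrium), and the substrate-bound alkylidyne then engages the second alkyne in the same way. The closest known reaction type is ring-closing alkyne metathesis of bis(methyl-capped) diynes bearing propargylic silyl ethers with triarylsilanolate molybdenum alkylidynes. The 14-membered carbocycle (C1–C14) closes end to end through the C11≡C12 bond, and a ring of this size should hold the linear C10–C11≡C12–C13 unit without strain. No stereocentre is created; C1, C7, C8 and C10 are spectators and Z-C3=C4 is untouched. The step needs chemoselectivity for the alkynes over the alkene, the epoxide and the silyl ethers, which is inherent to the alkylidyne with its bulky silanolate ligands. It also needs ring closure over oligomerisation, which is secured by 2 mM dilution and by the reversibility of oligomer formation.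

Step 20
Reactants: 29 cycloalkyne bis(triethylsilyl) ether
Product: 30 (1R,3Z,7S,8R,10S)-7,8-epoxy-15-(triethylsilyloxy)-20-norcembr-3-en-11-yn-10-ol
Conditions: HF·pyridine, pyridine, THF, 0 °C, stopped at full conversion of 29
Reagents that add atoms: none
Why: Fluoride desilylation under pyridine buffering should remove the secondary propargylic silyl ether much faster than the hindered tertiary one, and the buffered medium does not open the epoxide.

Step 21
Reactants: 30 macrocyclic propargylic alcohol
Product: 31 (1R,3Z,7S,8R,10S,11Z)-12-[benzyl(dimethyl)silyl]-7,8-epoxy-15-(triethylsilyloxy)-20-norcembra-3,11-dien-10-ol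
Conditions: [Cp*Ru(MeCN)3]PF6 (10 mol%), BnMe2SiH, CH2Cl2, 0 °C to rt
Reagents that add atoms: benzyldimethylsilane, C[SiH](C)Cc1ccccc1
Why: Ruthenium-catalysed trans-hydrosilylation of the propargylic alcohol delivers H and Si anti across the alkyne and places silicon on the carbon distal to the hydroxyl (C12), cis to C10.

Step 22
Reactants: 31 vinylsilane
Product: 32 (1R,3Z,7S,8R,10S,11Z)-7,8-epoxy-12-iodo-15-(triethylsilyloxy)-20-norcembra-3,11-dien-10-ol
Conditions: N-iodosuccinimide, 2,6-lutidine, (CF3)2CHOH, 0 °C, short reaction time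
Reagents that add atoms: N-iodosuccinimide, O=C1CCC(=O)N1I
Why: Iododesilylation, by ipso attack of iodonium on the vinylsilane and loss of the β-silyl group, replaces silicon by iodine with retention of the alkene geometry, the fluorinated alcohol making the exchange fast at 0 °C.

Step 23
Reactants: 32 vinyl iodide
Product: 33 (1R,3Z,7S,8R,10S,11E)-7,8-epoxy-15-(triethylsilyloxy)cembra-3,11-dien-10-ol
Conditions: Me2Zn, Pd(PPh3)4 (10 mol%), THF, 0 to 45 °C
Reagents that add atoms: dimethylzinc, C[Zn]C
Why: Negishi coupling of the alkenyl iodide with Me2Zn proceeds with retention at C12 and gives the E-trisubstituted C11=C12 alkene, the free hydroxyl being carried as its zinc alkoxide.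

Step 24
Reactants: 33 C15 silyl ether
Product: 34 (1R,3Z,7S,8R,10S,11E)-7,8-epoxycembra-3,11-diene-10,15-diol
Conditions: Bu4NF, THF, rt
Reagents that add atoms: none
Why: Fluoride cleavage of the tertiary silyl ether frees the C15 hydroxyl under non-acidic conditions that the epoxide tolerates.

Step 25
Reactants: 34 diol
Product: 35 (1R,3Z,7S,8R,10S,11E)-7,8-epoxy-15-hydroxycembra-3,11-dien-10-yl acetate (CNP0254503.1)
Conditions: Ac2O, pyridine, DMAP (cat.), CH2Cl2, 0 °C
Reagents that add atoms: acetic anhydride, CC(=O)OC(C)=O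
Why: Acylation with Ac2O/pyridine is selective for the secondary allylic C10 hydroxyl over the hindered tertiary C15 hydroxyl.

## Compound list

1 | but-2-yn-1-ol | CC#CCO | starting material
2 | sodium cyclic alkenylalanate of 1 (O–Al–C3 five-membered ring, two 2-methoxyethoxy ligands) | [Na+].CC1=CCO[Al-]1(OCCOC)OCCOC | intermediate
3 | (2Z)-3-iodobut-2-en-1-ol | OC/C=C(/C)I | intermediate
4 | (2Z)-1-bromo-3-iodobut-2-ene | BrC/C=C(/C)I | intermediate
5 | hept-5-ynoic acid | CC#CCCCC(=O)O | starting material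
6 | (4S)-4-benzyl-1,3-oxazolidin-2-one | O=C1N[C@@H](Cc2ccccc2)CO1 | starting material
7 | hept-5-ynoic pivalic anhydride | CC#CCCCC(=O)OC(=O)C(C)(C)C | intermediate
8 | (4S)-4-benzyl-3-(hept-5-ynoyl)-1,3-oxazolidin-2-one | CC#CCCCC(=O)N1[C@@H](Cc2ccccc2)COC1=O | intermediate
9 | sodium Z-enolate of 8 | [Na+].CC#CCC/C=C(\[O-])N1[C@@H](Cc2ccccc2)COC1=O | intermediate
10 | (4S)-4-benzyl-3-[(2R)-2-[(2Z)-3-iodobut-2-en-1-yl]hept-5-ynoyl]-1,3-oxazolidin-2-one | CC#CCC[C@H](C/C=C(/C)I)C(=O)N1[C@@H](Cc2ccccc2)COC1=O | intermediate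
11 | methyl (2R)-2-[(2Z)-3-iodobut-2-en-1-yl]hept-5-ynoate | CC#CCC[C@H](C/C=C(/C)I)C(=O)OC | intermediate
12 | (3R)-3-[(2Z)-3-iodobut-2-en-1-yl]oct-6-yn-2-one | CC#CCC[C@H](C/C=C(/C)I)C(C)=O | intermediate
13 | (3R)-3-[(2Z)-3-iodobut-2-en-1-yl]-2-methyloct-6-yn-2-ol | CC#CCC[C@H](C/C=C(/C)I)C(C)(C)O | intermediate
14 | triethyl{[(3R)-3-[(2Z)-3-iodobut-2-en-1-yl]-2-methyloct-6-yn-2-yl]oxy}silane (fragment A) | CC#CCC[C@H](C/C=C(/C)I)C(C)(C)O[Si](CC)(CC)CC | intermediate
15 | 4-methyl-5,6-dihydro-2H-pyran-2-one | CC1=CC(=O)OCC1 | starting material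
16 | 4-methyl-5,6-dihydro-2H-pyran-2-ol (anomers) | CC1=CC(O)OCC1 | intermediate
17 | (3Z)-3-methylhexa-3,5-dien-1-ol (fragment B) | C=C/C=C(/C)CCO | intermediate
18 | bis-borylated alkene from 17 (B-alkyl-9-BBN at C5, O-9-BBN borinate at C10) | C(CB1C2CCCC1CCC2)/C=C(/C)CCOB1C2CCCC1CCC2 | intermediate
19 | (3Z,7Z,10R)-3,7-dimethyl-10-[2-(triethylsilyloxy)propan-2-yl]pentadeca-3,7-dien-13-yn-1-ol | CC#CCC[C@H](C/C=C(/C)CC/C=C(/C)CCO)C(C)(C)O[Si](CC)(CC)CC | intermediate
20 | (3Z,7Z,10R)-3,7-dimethyl-10-[2-(triethylsilyloxy)propan-2-yl]pentadeca-3,7-dien-13-ynal | CC#CCC[C@H](C/C=C(/C)CC/C=C(/C)CC=O)C(C)(C)O[Si](CC)(CC)CC | intermediate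
21 | (4RS,6Z,10Z,13R)-6,10-dimethyl-13-[2-(triethylsilyloxy)propan-2-yl]octadeca-6,10-dien-2,16-diyn-4-ol | CC#CCC[C@H](C/C=C(/C)CC/C=C(/C)CC(O)C#CC)C(C)(C)O[Si](CC)(CC)CC | intermediate
22 | (6Z,10Z,13R)-6,10-dimethyl-13-[2-(triethylsilyloxy)propan-2-yl]octadeca-6,10-dien-2,16-diyn-4-one | CC#CCC[C@H](C/C=C(/C)CC/C=C(/C)CC(=O)C#CC)C(C)(C)O[Si](CC)(CC)CC | intermediate
23 | (4S,6Z,10Z,13R)-6,10-dimethyl-13-[2-(triethylsilyloxy)propan-2-yl]octadeca-6,10-dien-2,16-diyn-4-ol | CC#CCC[C@H](C/C=C(/C)CC/C=C(/C)C[C@H](O)C#CC)C(C)(C)O[Si](CC)(CC)CC | intermediate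
24 | tert-butyl carbonate of 23 (C10–OCO2t-Bu) | CC#CCC[C@H](C/C=C(/C)CC/C=C(/C)C[C@H](OC(=O)OC(C)(C)C)C#CC)C(C)(C)O[Si](CC)(CC)CC | intermediate
25 | cyclic iodocarbonate (1,3-dioxan-2-one through O–C10 and O–C8, iodine on C7; 1R,3Z,7R,8R,10S) | CC#CCC[C@H](C/C=C(/C)CC[C@@H](I)[C@@]1(C)C[C@@H](C#CC)OC(=O)O1)C(C)(C)O[Si](CC)(CC)CC | intermediate
26 | iodo diol (C7–I, C8–OH, C10–OH; 1R,3Z,7R,8R,10S) | CC#CCC[C@H](C/C=C(/C)CC[C@@H](I)[C@](C)(O)C[C@H](O)C#CC)C(C)(C)O[Si](CC)(CC)CC | intermediate
27 | acyclic epoxy diyne alcohol (C10–OH, C15–OSiEt3; 1R,3Z,7S,8R,10S) | CC#CCC[C@H](C/C=C(/C)CC[C@@H]1O[C@]1(C)C[C@H](O)C#CC)C(C)(C)O[Si](CC)(CC)CC | intermediate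
28 | acyclic epoxy diyne bis(triethylsilyl) ether (1R,3Z,7S,8R,10S) | CC#C[C@@H](O[Si](CC)(CC)CC)C[C@@]1(C)O[C@H]1CC/C(C)=C\C[C@H](C(C)(C)O[Si](CC)(CC)CC)CCC#CC | intermediate
29 | (1R,3Z,7S,8R,10S)-7,8-epoxy-10,15-bis(triethylsilyloxy)-20-norcembr-3-en-11-yne | CC[Si](CC)(CC)O[C@@H]1C#CCC[C@@H](C(C)(C)O[Si](CC)(CC)CC)C/C=C(/C)CC[C@@H]2O[C@]2(C)C1 | intermediate
30 | (1R,3Z,7S,8R,10S)-7,8-epoxy-15-(triethylsilyloxy)-20-norcembr-3-en-11-yn-10-ol | O[C@@H]1C#CCC[C@@H](C(C)(C)O[Si](CC)(CC)CC)C/C=C(/C)CC[C@@H]2O[C@]2(C)C1 | intermediate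
31 | (1R,3Z,7S,8R,10S,11Z)-12-[benzyl(dimethyl)silyl]-7,8-epoxy-15-(triethylsilyloxy)-20-norcembra-3,11-dien-10-ol | O[C@@H]1/C=C(\[Si](C)(C)Cc3ccccc3)CC[C@@H](C(C)(C)O[Si](CC)(CC)CC)C/C=C(/C)CC[C@@H]2O[C@]2(C)C1 | intermediate
32 | (1R,3Z,7S,8R,10S,11Z)-7,8-epoxy-12-iodo-15-(triethylsilyloxy)-20-norcembra-3,11-dien-10-ol | O[C@@H]1/C=C(\I)CC[C@@H](C(C)(C)O[Si](CC)(CC)CC)C/C=C(/C)CC[C@@H]2O[C@]2(C)C1 | intermediate
33 | (1R,3Z,7S,8R,10S,11E)-7,8-epoxy-15-(triethylsilyloxy)cembra-3,11-dien-10-ol | O[C@@H]1/C=C(\C)CC[C@@H](C(C)(C)O[Si](CC)(CC)CC)C/C=C(/C)CC[C@@H]2O[C@]2(C)C1 | intermediate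
34 | (1R,3Z,7S,8R,10S,11E)-7,8-epoxycembra-3,11-diene-10,15-diol | O[C@@H]1/C=C(\C)CC[C@@H](C(C)(C)O)C/C=C(/C)CC[C@@H]2O[C@]2(C)C1 | intermediate
35 | (1R,3Z,7S,8R,10S,11E)-7,8-epoxy-15-hydroxycembra-3,11-dien-10-yl acetate (CNP0254503.1) | CC(=O)O[C@@H]1/C=C(\C)CC[C@@H](C(C)(C)O)C/C=C(/C)CC[C@@H]2O[C@]2(C)C1 | target

## Step count and risks

Total: 25 steps. Longest linear sequence: 22 steps (steps 1, 2, 4–7, 10–25, from but-2-yn-1-ol).

Steps most likely to fail:

Step 22 (iododesilylation). Electrophilic iodine may be captured at the C3=C4 alkene with participation of the C15 oxygen. The fluorinated alcohol may assist opening of the C7–C8 epoxide by the C10 hydroxyl. The β-silyl cation may rotate before silicon is lost, which would erode the alkene geometry. The fallback sets out from 30 and replaces steps 21 and 22 by hydroxyl-directed trans-hydroalumination and iodination. NaAlH2(OCH2CH2OMe)2 in THF at 0 °C adds hydride to C11 and aluminium to C12 within the five-membered cyclic alkenylalanate F1. N-iodosuccinimide at −78 °C then cleaves the C–Al bond with retention, much faster than any alkene reacts, and gives vinyl iodide 32, where the route is rejoined.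

Step 16 (iodocarbonate cyclisation). Iodine monobromide may add across the remote C3=C4 alkene. Facial selectivity at C8 may erode because the methyl group and the iodoalkyl arm compete for the equatorial site of the chair. The fallback sets out from 23 and uses hydroxyl-directed epoxidation with VO(acac)2 (5 mol%) and t-BuOOH in CH2Cl2 at 0 °C to rt. Only the alkene within reach of the vanadate ester of C10–OH is oxidised. The Z substituent C6 enforces, through allylic strain, the chair with the C10 propynyl group equatorial, so oxygen should be delivered syn to C10–O. This gives epoxy alcohol 27 directly, where the route is rejoined, and steps 15–17 are skipped. This fallback makes no new compound.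

Step 19 (ring-closing alkyne metathesis). Intermolecular metathesis to dimers and oligomers may outrun ring closure. The alkylidyne may be deactivated by coordination to the epoxide or by opening it. The fallback keeps the C11≡C12 disconnection but moves the epoxide behind the ring closure. It sets out from 23: Et3SiCl/imidazole gives the epoxide-free diyne bis(triethylsilyl) ether F2. The same molybdenum alkylidyne under the same dilution closes it to the 14-membered cycloalkyne F3. Buffered HF·pyridine frees the C10 hydroxyl to give the macrocyclic propargylic alcohol F4. Boc2O/DMAP gives the macrocyclic tert-butyl carbonate F5. IBr at −85 °C gives the macrocyclic iodocarbonate F6, the ring alkyne being much less reactive toward iodonium than the C7=C8 alkene. K2CO3 in MeOH then gives 30, where the route is rejoined. The syn-selective chair closure is expected to hold in the ring but would have to be confirmed.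

Further compounds
F1 | step 22 | sodium cyclic alkenylalanate of 30 (O–Al–C12 five-membered ring, two 2-methoxyethoxy ligands) | [Na+].O3[C@@H]1/C=C(\[Al-]3(OCCOC)OCCOC)CC[C@@H](C(C)(C)O[Si](CC)(CC)CC)C/C=C(/C)CC[C@@H]2O[C@]2(C)C1
F0 | step 16 | none | none
F2 | step 19 | (4S,6Z,10Z,13R)-6,10-dimethyl-4-(triethylsilyloxy)-13-[2-(triethylsilyloxy)propan-2-yl]octadeca-6,10-dien-2,16-diyne | CC#CCC[C@H](C/C=C(/C)CC/C=C(/C)C[C@H](O[Si](CC)(CC)CC)C#CC)C(C)(C)O[Si](CC)(CC)CC
F3 | step 19 | (1R,3Z,7Z,10S)-10,15-bis(triethylsilyloxy)-20-norcembra-3,7-dien-11-yne | CC[Si](CC)(CC)O[C@@H]1C#CCC[C@@H](C(C)(C)O[Si](CC)(CC)CC)C/C=C(/C)CC/C=C(/C)C1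
F4 | step 19 | (1R,3Z,7Z,10S)-15-(triethylsilyloxy)-20-norcembra-3,7-dien-11-yn-10-ol | O[C@@H]1C#CCC[C@@H](C(C)(C)O[Si](CC)(CC)CC)C/C=C(/C)CC/C=C(/C)C1
F5 | step 19 | tert-butyl carbonate of F4 (C10–OCO2t-Bu) | CC(C)(C)OC(=O)O[C@@H]1C#CCC[C@@H](C(C)(C)O[Si](CC)(CC)CC)C/C=C(/C)CC/C=C(/C)C1
F6 | step 19 | macrocyclic iodocarbonate (1,3-dioxan-2-one through O–C10 and O–C8, iodine on C7; 1R,3Z,7R,8R,10S) | O=C1O[C@@H]2C#CCC[C@@H](C(C)(C)O[Si](CC)(CC)CC)C/C=C(/C)CC[C@@H](I)[C@@](C)(C2)O1
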